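## Structural features

The target is a germacranolide. A ten-membered carbocycle (C1–C10) is trans-fused at C6–C7 to an α-methylene-γ-butyrolactone (C11, C12, C13, O on C6). The carbocycle is a cis,cis-cyclodeca-1,6-diene: C4=C5 (bearing C15H2OH) and C9=C10 (bearing C14H3) both have their ring bonds cis, and each is flanked by two oxygenated allylic carbons (C3/C6 and C8/C1). The stereocentres form a contiguous triad, C6 (α-O), C7 (β-C11) and C8 (β-O), and an anti-1,3 pair, C1 (α-OH) and C3 (β-OAc), separated by C2H2. C1/C6 and C3/C8 face each other in a 1,6-relationship across the ring. Five oxygen functions must be told apart (free C1-OH, C3 acetate, free C15-OH, C8 tiglate, lactone O at C6), and the 1,3-related hydroxy/ester pairs can exchange acyl groups. The exocyclic enoate (a Michael acceptor), the allylic esters and every β-acyloxy or β-hydroxy ketone on the way (elimination, retro-aldol, hemiketal formation) are fragile. The real difficulty is to close the strained ten-membered ring while fixing two Z-trisubstituted alkenes and setting stereocentres on a floppy ring. The key step exploits two features. Because C9=C10 is cis, the atoms C1, C10, C9, C8, C7 and C6 fold into a cyclohexene once an extra C1–C6 bond joins the two 1,6-related oxygenated carbons. The remaining arc C1(=O)–C2H2–C3H(O)–C4=C5H–C6(=O) is then the exact retron of an acetylenic dioxy-Cope rearrangement, so the ring is made by four-atom enlargement of a cyclohexenediol and not by cyclising a chain.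

## Logic of the disconnections

24 to 23: the O15–Si bond is cut. The primary allylic alcohol stays masked to the end so that no oxidation or acylation step has to distinguish it. The forward step must be a fluoride cleavage that spares two esters and the enoate.

23 to 22 to 21: the C12=O oxidation level is lowered to the lactol, and the C11=C13 bond is cut. The methylene group is brought in at the aldehyde (lactol) level, where amine catalysis suffices. No ester enolate is then needed in a molecule that already carries the acetate and the tiglate. The demand is that the lactol opens enough to react as an aldehyde.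

21 to 20: the O6–C12 bond is cut, and C12 returns to a dioxolane. This keeps C11–C12 as a saturated, π-free side chain through the key step. The forward step needs mild acid only.

20 to 19: the C1–H bond is cut (ketone at C1). C1 is a simple alkenyl/methylene ketone, a good case for catalyst control, and its alcohol needs no protection because it stays free in 24.

19 to 17 and 18: the C6–H bond and the O8–acyl bond are cut together. One operation delivers the hydride to C6 (1,3-anti to O8) and leaves the hydride donor on O8 as the tiglate. This removes one acylation and one protecting-group decision. The demand is a free C8-OH next to the C6 ketone.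

17 to 16 to 15 (key): the C3–C4 bond is cut and C1–C6 is reconnected. The ten-membered (Z,Z)-dienedione collapses to a cyclohexene-1,2-diol that carries a two-carbon alkenyl arm on C1 and a four-carbon alkynyl arm on C6. The medium ring, the geometry of both alkenes and C3 are all traded for a six-membered ring. The forward step must be periselective, must transfer chirality from C1 to C3, and must not lose the β-acetoxy group.

15 to 14 to 13: three O–Si bonds and the O–C3 bond are cut (acetic acid taken off a terminal alkyne). The C3 acetate of 24 is thus already present as the enol ester terminus of the rearrangement. The demand is anti-Markovnikov, Z-selective addition to the terminal alkyne only.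

13 to 12 to 11: the C8–H bond is cut, and the C8 ketone is returned to its dimethyl ketal. C8 is set on the rigid ring next to C7. The ketal may only be opened once C1 and C6 are quaternary, because aromatisation is blocked only then.

11 to 9 and 10, and 9 to 8 to 6 and 7: the C5–C6 and C1–C2 bonds are cut. Both arms come from commercial alkynes by two carbonyl additions. The demand is the cis-1β,6β-diol, which the ring substituents should favour.

6 to 5 to 4 to 2 and 3: the C6–O and C7–C11 bonds are cut. One catalytic conjugate addition sets C7, the only stereocentre from which all others are relayed, and its enolate is used to oxygenate C6.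

2 to 1: one C8–O bond is cut (oxidative dearomatisation). All six ring-B carbons, C14 and the C1/C8 oxygens come from one cheap phenol.

## Other disconnections considered

Alternative 1: Cut C6–C7 (and O6–C12). This is the plan that comes to mind first. The forward key step is an intramolecular Barbier/Nozaki–Hiyama-type 2-(alkoxycarbonyl)allylation of the open-chain bromo ester enal A1, followed by lactonisation. It forms the lactone and the ring at once. However, the ten-membered ring is closed end to end at high dilution, and the C6/C7 outcome depends on an unknown macrocyclic transition state. A1 contains a Z-enal that can isomerise. It also needs both Z-trisubstituted alkenes, three separate carbinol centres and full oxygen differentiation before the ring exists. The chosen plan draws both alkene geometries from ring constraints and builds C2–C5 from two commercial alkynes.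

Alternative 2: Cut C6–C7 and reconnect C6–O–C13. The forward key step is a [2,3]-Wittig ring contraction of the 13-membered bis-allylic ether A2, which would set C6, C7 and the exocyclic methylene together. The carbanion needed at C6 is an allyl anion delocalised onto C4. C4 carries two β-leaving groups (O on C3 and O on C15), so elimination should outrun the shift. Deprotonation can also occur at C13, and [1,2]-shift competes. The strong base forbids esters, so more protecting-group steps are needed, and a macro-etherification is required first. Two ring-forming events are spent on one ring.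

Alternative 3: Cut C1–C2 and reconnect C1–C6. The forward key step is a Dowd–Beckwith-type four-atom radical ring expansion of the iodo ketone A3: the C2 radical adds to the C1 carbonyl, and the alkoxy radical cleaves C1–C6. It uses the same hidden bond and runs under mild conditions. However, C6 would be created by hydrogen transfer to a planar allyl radical, with control neither of the face nor of C6 versus C4. Premature reduction of the primary radical also competes. The side chain, with C3 and the Z-alkene, needs its own multi-step synthesis. The chosen plan sets C6 by a directed hydride shift and is shorter.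

Key step: step 11

Assumption: the germacrane numbering of the target (C1–C15; lactone O on C6, tiglate on C8) is kept for every intermediate. α/β refer to the flat projection in which H-7 is α, so the C7–C11 bond is β.

Assumption: in step 2 the ligand enantiomer is the one that delivers the nucleophile to the face giving the 7β side chain.

## Steps

Step 1
Reactants: 1 4-methoxy-2-methylphenol
Product: 2 4,4-dimethoxy-2-methylcyclohexa-2,5-dien-1-one
Conditions: PhI(OAc)2, MeOH, 0 °C
Reagents that add atoms: methanol, CO
Why: Oxidative dearomatisation of a 4-alkoxyphenol with iodine(III) in methanol should give the quinone monoketal, which already holds C1=O, C10–C14, C9 and C8 at the ketone level and the unsubstituted enone arm C6=C7.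

Step 2
Reactants: 2 4,4-dimethoxy-2-methylcyclohexa-2,5-dien-1-one; 3 (1,3-dioxolan-2-ylmethyl)magnesium bromide
Product: 4 6-(1,3-dioxolan-2-ylmethyl)-5,5-dimethoxy-3-methyl-2-(trimethylsilyloxy)cyclohexa-1,3-diene (C7 side chain β)
Conditions: CuBr·SMe2 (5 mol %), Josiphos-type ferrocenyl diphosphine (6 mol %), TMSCl, t-BuOMe, −78 °C
Reagents that add atoms: chlorotrimethylsilane, C[Si](C)(C)Cl
Why: Copper-catalysed asymmetric conjugate addition of a Grignard reagent should attack C7, because the other enone arm is α-methylated and slower. The chiral copper complex sets C7. TMSCl traps the enolate regiospecifically as the C1=C6 enol ether.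

Step 3
Reactants: 4 6-(1,3-dioxolan-2-ylmethyl)-5,5-dimethoxy-3-methyl-2-(trimethylsilyloxy)cyclohexa-1,3-diene
Product: 6 trans-5-(1,3-dioxolan-2-ylmethyl)-6-hydroxy-4,4-dimethoxy-2-methylcyclohex-2-en-1-one (7β side chain; 6α-OH), via 6α-silyloxy enone 5 (not isolated)
Conditions: mCPBA, hexane–CH2Cl2, −20 °C; then citric acid (cat.), MeOH, 0 °C
Reagents that add atoms: 3-chloroperbenzoic acid, OOC(=O)c1cccc(Cl)c1
Why: Rubottom oxidation should epoxidise the electron-rich C1=C6 enol ether anti to the C7 side chain. Silyl migration and mild methanolysis then give the α-hydroxy ketone. The C6 configuration is of no consequence because C6 is oxidised in step 5.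

Step 4
Reactants: 6 trans-5-(1,3-dioxolan-2-ylmethyl)-6-hydroxy-4,4-dimethoxy-2-methylcyclohex-2-en-1-one; 7 ethynylmagnesium bromide
Product: 8 5-(1,3-dioxolan-2-ylmethyl)-1-ethynyl-4,4-dimethoxy-2-methylcyclohex-2-ene-1,6-diol (1β-OH; 1α-ethynyl; 6α-OH; 7β side chain)
Conditions: 7 (3 equiv), THF, −78 to −20 °C; H2O
Reagents that add atoms: none
Why: 1,2-Addition of the slim acetylide to the enone should follow the axial trajectory on the face opposite the equatorial C7 side chain. This is the usual sense for 5-substituted cyclohexenones. It gives 1α-ethynyl/1β-OH and makes C1 quaternary, which blocks aromatisation from here on.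

Step 5
Reactants: 8 5-(1,3-dioxolan-2-ylmethyl)-1-ethynyl-4,4-dimethoxy-2-methylcyclohex-2-ene-1,6-diol
Product: 9 6-(1,3-dioxolan-2-ylmethyl)-2-ethynyl-2-hydroxy-5,5-dimethoxy-3-methylcyclohex-3-en-1-one (C6 ketone; 1β-OH; 1α-ethynyl; 7β side chain)
Conditions: Dess–Martin periodinane, CH2Cl2, 0 °C to rt
Reagents that add atoms: none
Why: Dess–Martin oxidation touches only the secondary C6 carbinol. The neutral medium should leave the ketal, the dioxolane and H-7 (now α to a ketone and β to the ketal) undisturbed.

Step 6
Reactants: 9 6-(1,3-dioxolan-2-ylmethyl)-2-ethynyl-2-hydroxy-5,5-dimethoxy-3-methylcyclohex-3-en-1-one; 10 tert-butyldimethyl(prop-2-yn-1-yloxy)silane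
Product: 11 cis-1β,6β-diol 1α-ethynyl-6α-[3-(tert-butyldimethylsilyloxy)prop-1-ynyl]-7β-(1,3-dioxolan-2-ylmethyl)-8,8-dimethoxy-10-methylcyclohex-9-ene-1,6-diol
Conditions: 10, n-BuLi, THF, −78 °C; LaCl3·2LiCl (30 mol %); 9, −78 °C; H2O
Reagents that add atoms: none
Why: Acetylide 1,2-addition. The lanthanum salt should suppress enolisation and loss of methanol. The β face of C6 is screened by the axial ketal methoxy group and the C7 side chain, so attack from the α face should give the 6β-alcohol, that is the cis-diol.

Step 7
Reactants: 11 cis-1β,6β-diol with C8 dimethyl ketal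
Product: 12 C8 enone 4α-ethynyl-5α-[3-(tert-butyldimethylsilyloxy)prop-1-ynyl]-6β-(1,3-dioxolan-2-ylmethyl)-4β,5β-dihydroxy-3-methylcyclohex-2-en-1-one
Conditions: PPTS (cat.), acetone–H2O, rt
Reagents that add atoms: water, O
Why: An allylic dimethyl ketal hydrolyses far faster than an aldehyde dioxolane or a primary TBS ether. With C1 and C6 quaternary, the released enone cannot tautomerise to an arene.

Step 8
Reactants: 12 C8 enone
Product: 13 1β,6β,8β-triol 1α-ethynyl-6α-[3-(tert-butyldimethylsilyloxy)prop-1-ynyl]-7β-(1,3-dioxolan-2-ylmethyl)-10-methylcyclohex-9-ene-1,6,8-triol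
Conditions: L-Selectride, THF, −78 °C; H2O
Reagents that add atoms: none
Why: The bulky hydride should reduce 1,2, because the β-carbon C10 is fully substituted. It should approach from the α face, because the β face carries the axial C6 oxygen in a 1,3-relationship and the C7 side chain. This gives the 8β-alcohol cis to the side chain.

Step 9
Reactants: 13 1β,6β,8β-triol
Product: 14 1α-[(Z)-2-acetoxyvinyl] triol (C2=C3 Z; acetate on C3)
Conditions: Ru(η3-methallyl)2(dppe) (3 mol %), AcOH, toluene, 65 °C
Reagents that add atoms: acetic acid, CC(=O)O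
Why: Ruthenium-catalysed anti-Markovnikov addition of a carboxylic acid runs through a vinylidene. It can therefore only engage the terminal alkyne, and it should give the Z-enol ester even on tertiary propargylic alcohols. The future C3 acetate is now in place.

Step 10
Reactants: 14 1α-[(Z)-2-acetoxyvinyl] triol
Product: 15 1β,6β,8β-tris(trimethylsilyl) ether of 14
Conditions: 1-(trimethylsilyl)imidazole, CH2Cl2, 40 °C
Reagents that add atoms: 1-(trimethylsilyl)imidazole, C[Si](C)(C)n1ccnc1
Why: Neutral silylation covers both tertiary alcohols and C8-OH without a Lewis acid that would open the dioxolane. It removes every O–H that could start retro-ene cleavage or acyl transfer on heating.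

Step 11
Reactants: 15 1β,6β,8β-tris(trimethylsilyl) ether
Product: 17 (4Z,9Z)-3β-acetoxy-8β-hydroxy-15-(tert-butyldimethylsilyloxy)-7β-(1,3-dioxolan-2-ylmethyl)-10-methylcyclodeca-4,9-diene-1,6-dione, via ten-membered bis-enol silyl ether 16 (not isolated)
Conditions: degassed o-dichlorobenzene (0.01 M), BHT (cat.), silylated glass, 185 °C; then 0.5 M aq citric acid, THF, 0 °C
Reagents that add atoms: none
Why: A thermal [3,3]-sigmatropic shift of the 1,5-enyne C3=C2–C1–C6–C5≡C4 (the siloxy variant of the acetylenic oxy-Cope rearrangement; closest known type: the four-carbon ring enlargement of 1,2-dialkenylcyclohexane-1,2-diols to cyclodecane-1,6-diones) makes C3–C4 while the doubly oxygenated, fully substituted C1–C6 bond breaks, so the cyclohexene becomes the ten-membered ring without any end-to-end cyclisation. The only ring closed is the carbocycle, and it is closed by ring enlargement through a six-centre half-chair array in which C3 bonds to C4, not by an exo or endo attack at high dilution. C9=C10 stays cis because it is carried over from the six-membered ring, and C4=C5 should become cis when the siloxyallene of 16 is protonated at C5 from the open exocyclic C15 side. The one new stereocentre, C3, is set by suprafacial chirality transfer from C1: the Z-acetoxy group has to sit inside (pseudo-axial) and should do so next to the C1 oxygen rather than next to ring carbon C10, which selects one half-chair and places the acetate on the β face. The periselectivity needed is secured by the substrate: the C7 side chain has no π bond, the ring alkene C9=C10 lies almost in the plane of the C1–C6 bond and cannot overlap with it, and the silyl ethers exclude retro-ene cleavage. The driving force is the release of the two congested vicinal quaternary carbons and the gain of two enol ether units, and the hydrolysis then removes 16 irreversibly. C7 and C8 are spectators, and the weakly acidic work-up is chosen so that H-7 is not exchanged and neither the β-acetoxy nor the β-hydroxy group is eliminated.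

Step 12
Reactants: 17 3β-acetoxy-8β-hydroxy-1,6-dione; 18 (E)-2-methylbut-2-enal
Product: 19 3β-acetoxy-6α-hydroxy-8β-tigloyloxy-1-ketone (4Z,9Z; 15-OTBS; 7β-dioxolanylmethyl)
Conditions: 18 (6 equiv), SmI2 (25 mol %), THF, −10 °C
Reagents that add atoms: none
Why: Evans–Tishchenko reduction. The hemiacetal of 18 on C8-OH, held to the C6 ketone by samarium(III), shifts its hydride through a chair six-membered array. This should give the 1,3-anti 6α-alcohol and leave the oxidised donor on O8 as the tiglate. The C1 ketone is out of reach of this delivery.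

Step 13
Reactants: 19 3β-acetoxy-6α-hydroxy-8β-tigloyloxy-1-ketone
Product: 20 1α,6α-diol (3β-OAc; 8β-OTig; 15-OTBS; 7β-dioxolanylmethyl)
Conditions: (R)-Me-CBS (20 mol %), BH3·SMe2, THF, −40 °C; H2O
Reagents that add atoms: none
Why: Corey–Bakshi–Shibata reduction. The α-methylated alkenyl arm (C10) acts as the large group and C2H2 as the small one, so the (R)-catalyst should give the (1S)-alcohol (1α, anti to the C3 acetate), with 1,2-selectivity and tolerance of the esters.

Step 14
Reactants: 20 1α,6α-diol
Product: 21 6α,12-lactol (C12 hemiacetal; anomers)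
Conditions: PPTS (cat.), acetone–H2O, 40 °C
Reagents that add atoms: water, O
Why: The neighbouring C6-OH should open the dioxolane by five-membered-ring transacetalisation, which makes the hydrolysis much easier than that of an isolated dioxolane. C8 is esterified, so only O6 can close the ring.

Step 15
Reactants: 21 6α,12-lactol
Product: 22 11(13)-methylene lactol
Conditions: 37 % aq HCHO, pyrrolidine (10 mol %), 4-(dimethylamino)benzoic acid (20 mol %), CH2Cl2, 40 °C
Reagents that add atoms: formaldehyde, C=O
Why: Amine-catalysed α-methylenation of an aldehyde (enamine, Mannich addition, elimination) acts on the open hydroxy-aldehyde form of the lactol. It needs no strong base, so the acetate, the tiglate and the free C1-OH should survive.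

Step 16
Reactants: 22 11(13)-methylene lactol
Product: 23 15-O-(tert-butyldimethylsilyl) derivative of the target
Conditions: TEMPO (10 mol %), PhI(OAc)2, CH2Cl2, rt
Reagents that add atoms: none
Why: Oxoammonium oxidation takes lactols much faster than hindered secondary alcohols. The α-methylene-γ-lactone should therefore form while C1-OH stays untouched and C15 is still silylated.

Step 17
Reactants: 23 15-O-(tert-butyldimethylsilyl) derivative of the target
Product: 24 target
Conditions: HF·pyridine, pyridine, THF, 0 °C
Reagents that add atoms: none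
Why: Buffered fluoride cleavage of the primary allylic TBS ether is neither basic nor strongly acidic. Acyl migration between O3, O15 and O1 and addition to the enoate should therefore be avoided.

## Compound list

1 | 4-methoxy-2-methylphenol | COc1ccc(O)c(C)c1 | starting material
2 | 4,4-dimethoxy-2-methylcyclohexa-2,5-dien-1-one | CC1=CC(OC)(OC)C=CC1=O | intermediate
3 | (1,3-dioxolan-2-ylmethyl)magnesium bromide | Br[Mg]CC1OCCO1 | starting material
4 | 6-(1,3-dioxolan-2-ylmethyl)-5,5-dimethoxy-3-methyl-2-(trimethylsilyloxy)cyclohexa-1,3-diene (C7 side chain β) | CC1=CC(OC)(OC)[C@@H](CC2OCCO2)C=C1O[Si](C)(C)C | intermediate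
5 | 6α-silyloxy enone: trans-5-(1,3-dioxolan-2-ylmethyl)-4,4-dimethoxy-2-methyl-6-(trimethylsilyloxy)cyclohex-2-en-1-one | CC1=CC(OC)(OC)[C@@H](CC2OCCO2)[C@H](O[Si](C)(C)C)C1=O | intermediate
6 | trans-5-(1,3-dioxolan-2-ylmethyl)-6-hydroxy-4,4-dimethoxy-2-methylcyclohex-2-en-1-one (7β side chain; 6α-OH) | CC1=CC(OC)(OC)[C@@H](CC2OCCO2)[C@H](O)C1=O | intermediate
7 | ethynylmagnesium bromide | C#C[Mg]Br | starting material
8 | 5-(1,3-dioxolan-2-ylmethyl)-1-ethynyl-4,4-dimethoxy-2-methylcyclohex-2-ene-1,6-diol (1β-OH; 1α-ethynyl; 6α-OH; 7β side chain) | CC1=CC(OC)(OC)[C@@H](CC2OCCO2)[C@H](O)[C@]1(O)C#C | intermediate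
9 | 6-(1,3-dioxolan-2-ylmethyl)-2-ethynyl-2-hydroxy-5,5-dimethoxy-3-methylcyclohex-3-en-1-one (C6 ketone; 1β-OH; 1α-ethynyl) | CC1=CC(OC)(OC)[C@@H](CC2OCCO2)C(=O)[C@]1(O)C#C | intermediate
10 | tert-butyldimethyl(prop-2-yn-1-yloxy)silane | C#CCO[Si](C)(C)C(C)(C)C | starting material
11 | cis-1β,6β-diol with 1α-ethynyl, 6α-[3-(TBSO)prop-1-ynyl], 7β-(1,3-dioxolan-2-ylmethyl), C8 dimethyl ketal | CC1=CC(OC)(OC)[C@@H](CC2OCCO2)[C@](O)(C#CCO[Si](C)(C)C(C)(C)C)[C@]1(O)C#C | intermediate
12 | C8 enone of 11 | CC1=CC(=O)[C@@H](CC2OCCO2)[C@](O)(C#CCO[Si](C)(C)C(C)(C)C)[C@]1(O)C#C | intermediate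
13 | 1β,6β,8β-triol | CC1=C[C@@H](O)[C@@H](CC2OCCO2)[C@](O)(C#CCO[Si](C)(C)C(C)(C)C)[C@]1(O)C#C | intermediate
14 | 1α-[(Z)-2-acetoxyvinyl]-1β,6β,8β-triol | CC1=C[C@@H](O)[C@@H](CC2OCCO2)[C@](O)(C#CCO[Si](C)(C)C(C)(C)C)[C@]1(O)/C=C\OC(C)=O | intermediate
15 | 1β,6β,8β-tris(trimethylsilyl) ether of 14 | CC1=C[C@@H](O[Si](C)(C)C)[C@@H](CC2OCCO2)[C@](O[Si](C)(C)C)(C#CCO[Si](C)(C)C(C)(C)C)[C@]1(O[Si](C)(C)C)/C=C\OC(C)=O | intermediate
16 | ten-membered bis-enol silyl ether (C1=C2 silyl enol ether, C4=C5=C6 siloxyallene, 3β-OAc, 8β-OTMS; allene axis not specified) | C[Si](C)(C)OC1=C=C(CO[Si](C)(C)C(C)(C)C)[C@@H](OC(C)=O)/C=C(\O[Si](C)(C)C)/C(C)=C\[C@@H](O[Si](C)(C)C)[C@H]1CC2OCCO2 | intermediate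
17 | (4Z,9Z)-3β-acetoxy-8β-hydroxy-15-(TBSO)-7β-(1,3-dioxolan-2-ylmethyl)-10-methylcyclodeca-4,9-diene-1,6-dione | O=C1/C=C(/CO[Si](C)(C)C(C)(C)C)[C@@H](OC(C)=O)CC(=O)/C(C)=C\[C@@H](O)[C@H]1CC2OCCO2 | intermediate
18 | (E)-2-methylbut-2-enal (tiglic aldehyde) | C/C=C(\C)C=O | starting material
19 | 3β-acetoxy-6α-hydroxy-8β-tigloyloxy-1-ketone | O[C@@H]1/C=C(/CO[Si](C)(C)C(C)(C)C)[C@@H](OC(C)=O)CC(=O)/C(C)=C\[C@@H](OC(=O)/C(C)=C/C)[C@H]1CC2OCCO2 | intermediate
20 | 1α,6α-diol (3β-OAc, 8β-OTig, 15-OTBS, 7β-dioxolanylmethyl) | O[C@@H]1/C=C(/CO[Si](C)(C)C(C)(C)C)[C@@H](OC(C)=O)C[C@H](O)/C(C)=C\[C@@H](OC(=O)/C(C)=C/C)[C@H]1CC2OCCO2 | intermediate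
21 | 6α,12-lactol (anomers) | C1C(O)O[C@@H]2/C=C(/CO[Si](C)(C)C(C)(C)C)[C@@H](OC(C)=O)C[C@H](O)/C(C)=C\[C@@H](OC(=O)/C(C)=C/C)[C@@H]12 | intermediate
22 | 11(13)-methylene lactol (anomers) | C=C1C(O)O[C@@H]2/C=C(/CO[Si](C)(C)C(C)(C)C)[C@@H](OC(C)=O)C[C@H](O)/C(C)=C\[C@@H](OC(=O)/C(C)=C/C)[C@@H]12 | intermediate
23 | 15-O-(tert-butyldimethylsilyl) derivative of the target | C=C1C(=O)O[C@@H]2/C=C(/CO[Si](C)(C)C(C)(C)C)[C@@H](OC(C)=O)C[C@H](O)/C(C)=C\[C@@H](OC(=O)/C(C)=C/C)[C@@H]12 | intermediate
24 | (1S,3S,6R,7R,8R,4Z,9Z)-3-acetoxy-1,15-dihydroxy-8-[(E)-2-methylbut-2-enoyloxy]germacra-4,9,11(13)-trien-12,6-olide | C=C1C(=O)O[C@@H]2/C=C(/CO)[C@@H](OC(C)=O)C[C@H](O)/C(C)=C\[C@@H](OC(=O)/C(C)=C/C)[C@@H]12 | target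

## Step count and least certain steps

Total step count: 17. Longest linear sequence: 17 steps from 1 (3, 7, 10 and 18 are bought).

**Step 11 (key step).**
- Risk: the Z-acetoxy group is forced into the inside position next to a silyloxy group, which raises the barrier. The shift may then be outrun by thermal decomposition or stop at an unfavourable equilibrium.
- Risk: leakage through the other half-chair would erode the C3 configuration.
- Risk: protonation of the allenyl ether from the wrong side would give the wrong C4=C5 geometry.
- Risk: loss of acetic acid or water from the β-oxygenated ketones may occur on work-up.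
- Fallback: a stepwise ring enlargement through the same hidden bond with known reactions, setting out from 6 and coming back at 17.
  - Allylmagnesium bromide adds to C1 of 6 to give the allyl carbinol F1.
  - Dess–Martin oxidation gives the ketol F2.
  - Lithiated 10 adds to C6 to give the propargylic diol F3.
  - Hydroxyl-directed trans-hydroalumination with Red-Al and iodination give the (Z)-vinyl iodide F4.
  - Lemieux–Johnson cleavage of the terminal alkene gives the aldehyde F5.
  - An intramolecular Nozaki–Hiyama–Kishi reaction closes the six-membered ring C1–C6 at C3–C4 to give the cis-decalin triol F6.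
  - Acetylation of the only secondary alcohol gives the 3-acetate F7.
  - PPTS in wet acetone gives the enone F8.
  - L-Selectride gives the 8β-alcohol F9.
  - Criegee cleavage of the C1/C6 glycol with Pb(OAc)4 gives 17.

**Step 2.**
- Risk: the β-oxygenated Grignard reagent may add 1,2.
- Risk: its magnesium salts may ionise the ketal and start aromatisation.
- Risk: the enantioselectivity with this unusual nucleophile on a dienone may be low.
- Fallback: resolution instead of asymmetric catalysis, setting out from 2 and coming back at 6.
  - Achiral CuI·2LiCl catalysis with TMSCl gives 4 together with the ent-dienol ether F10.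
  - Rubottom oxidation carries both on, the unwanted series passing through the ent-silyloxy enone F11 to the ent-hydroxy ketone F12.
  - A lipase with vinyl acetate acylates the unwanted enantiomer to the ent-acetate F13.
  - Unreacted 6 is separated.

**Step 8.**
- Risk: poor facial selectivity if the ring adopts the other half-chair.
- Risk: competing 1,4-reduction.
- Fallback: inversion instead of direct control, setting out from 12 and coming back at 13.
  - Luche reduction (axial hydride) gives the 8α-alcohol F14.
  - A Mitsunobu reaction with 4-nitrobenzoic acid gives the inverted 8β-(4-nitrobenzoate) F15.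
  - K2CO3 in methanol gives 13.

**Step 12.**
- Risk: hydride transfer from the hemiacetal of a conjugated aldehyde may be slow.
- Risk: C8-OH may be tied up by hemiketal formation with the C1 ketone across the Z-alkene.
- Risk: retro-aldol opening at C7–C8 or migration of the tiglate to O6 may intervene.
- Fallback: acylation first, then catalyst-controlled reduction, setting out from 17 and coming back at 20.
  - Tigloyl chloride and pyridine give the 8-O-tigloyl dione F16.
  - (R)-Me-CBS with excess BH3·SMe2 reduces both enone carbonyls, with the alkenyl arms acting as the large groups, to 20.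

**Step 15.**
- Risk: the lactol may open too little to enter the enamine cycle.
- Risk: the amine may add reversibly to the product.
- Risk: acyl migration may set in on prolonged warming.
- Fallback: methylenation at the lactone level, setting out from 21 and coming back at 23.
  - TEMPO/PhI(OAc)2 gives the saturated lactone F17.
  - LiHMDS (2.2 equiv, −78 °C; the lactone is the most acidic C–H acid present) and Eschenmoser's salt give the Mannich base F18.
  - Methyl iodide gives the methiodide F19.
  - NaHCO3 effects elimination to 23.

## Further compounds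

F1 | step 11 | allyl carbinol (1α-allyl, 1β-OH, 6α-OH, C8 ketal) | CC1=CC(OC)(OC)[C@@H](CC2OCCO2)[C@H](O)[C@]1(O)CC=C
F2 | step 11 | ketol (C6 ketone, 1α-allyl, 1β-OH) | CC1=CC(OC)(OC)[C@@H](CC2OCCO2)C(=O)[C@]1(O)CC=C
F3 | step 11 | propargylic diol (cis-1β,6β-diol, 1α-allyl) | CC1=CC(OC)(OC)[C@@H](CC2OCCO2)[C@](O)(C#CCO[Si](C)(C)C(C)(C)C)[C@]1(O)CC=C
F4 | step 11 | (Z)-vinyl iodide (iodine on C4, cis to C6) | CC1=CC(OC)(OC)[C@@H](CC2OCCO2)[C@](O)(/C=C(\I)CO[Si](C)(C)C(C)(C)C)[C@]1(O)CC=C
F5 | step 11 | aldehyde (C3 aldehyde, C4 iodide) | CC1=CC(OC)(OC)[C@@H](CC2OCCO2)[C@](O)(/C=C(\I)CO[Si](C)(C)C(C)(C)C)[C@]1(O)CC=O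
F6 | step 11 | cis-decalin triol (1β,6β-diol, 3β-OH, C8 ketal) | CC1=CC(OC)(OC)[C@@H](CC2OCCO2)[C@]3(O)C=C(CO[Si](C)(C)C(C)(C)C)[C@@H](O)C[C@]13O
F7 | step 11 | 3-acetate of the cis-decalin triol | CC1=CC(OC)(OC)[C@@H](CC2OCCO2)[C@]3(O)C=C(CO[Si](C)(C)C(C)(C)C)[C@@H](OC(C)=O)C[C@]13O
F8 | step 11 | enone (C8 ketone) of the decalin acetate | CC1=CC(=O)[C@@H](CC2OCCO2)[C@]3(O)C=C(CO[Si](C)(C)C(C)(C)C)[C@@H](OC(C)=O)C[C@]13O
F9 | step 11 | 8β-alcohol of the decalin acetate | CC1=C[C@@H](O)[C@@H](CC2OCCO2)[C@]3(O)C=C(CO[Si](C)(C)C(C)(C)C)[C@@H](OC(C)=O)C[C@]13O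
F10 | step 2 | ent-dienol ether (enantiomer of 4) | CC1=CC(OC)(OC)[C@H](CC2OCCO2)C=C1O[Si](C)(C)C
F11 | step 2 | ent-silyloxy enone (enantiomer of 5) | CC1=CC(OC)(OC)[C@H](CC2OCCO2)[C@@H](O[Si](C)(C)C)C1=O
F12 | step 2 | ent-hydroxy ketone (enantiomer of 6) | CC1=CC(OC)(OC)[C@H](CC2OCCO2)[C@@H](O)C1=O
F13 | step 2 | ent-acetate (acetate of the enantiomer of 6) | CC1=CC(OC)(OC)[C@H](CC2OCCO2)[C@@H](OC(C)=O)C1=O
F14 | step 8 | 8α-alcohol (C8 epimer of 13) | CC1=C[C@H](O)[C@@H](CC2OCCO2)[C@](O)(C#CCO[Si](C)(C)C(C)(C)C)[C@]1(O)C#C
F15 | step 8 | 8β-(4-nitrobenzoate) of 13 | CC1=C[C@@H](OC(=O)c2ccc(cc2)[N+](=O)[O-])[C@@H](CC3OCCO3)[C@](O)(C#CCO[Si](C)(C)C(C)(C)C)[C@]1(O)C#C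
F16 | step 12 | 8-O-tigloyl dione | O=C1/C=C(/CO[Si](C)(C)C(C)(C)C)[C@@H](OC(C)=O)CC(=O)/C(C)=C\[C@@H](OC(=O)/C(C)=C/C)[C@H]1CC2OCCO2
F17 | step 15 | saturated lactone (13-nor, C11H2) | C1C(=O)O[C@@H]2/C=C(/CO[Si](C)(C)C(C)(C)C)[C@@H](OC(C)=O)C[C@H](O)/C(C)=C\[C@@H](OC(=O)/C(C)=C/C)[C@@H]12
F18 | step 15 | Mannich base (11-dimethylaminomethyl lactone, C11 epimers) | CN(C)CC1C(=O)O[C@@H]2/C=C(/CO[Si](C)(C)C(C)(C)C)[C@@H](OC(C)=O)C[C@H](O)/C(C)=C\[C@@H](OC(=O)/C(C)=C/C)[C@@H]12
F19 | step 15 | methiodide of the Mannich base | C[N+](C)(C)CC1C(=O)O[C@@H]2/C=C(/CO[Si](C)(C)C(C)(C)C)[C@@H](OC(C)=O)C[C@H](O)/C(C)=C\[C@@H](OC(=O)/C(C)=C/C)[C@@H]12.[I-]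
A1 | alternative 1 | open-chain bromo ester enal (C6 aldehyde, C7=C11 with C13H2Br, 1-OTBS, 3-OAc, 8-OTig, 15-OTBS) | O=C/C=C(/CO[Si](C)(C)C(C)(C)C)[C@@H](OC(C)=O)C[C@H](O[Si](C)(C)C(C)(C)C)/C(C)=C\[C@@H](OC(=O)/C(C)=C/C)/C=C(\CBr)C(=O)OC
A2 | alternative 2 | 13-membered bis-allylic ether (C6–O–C13 in the ring, 12-OPMB, 1,3,8,15-tetra-OTBS) | O1C/C=C(/CO[Si](C)(C)C(C)(C)C)[C@@H](O[Si](C)(C)C(C)(C)C)C[C@H](O[Si](C)(C)C(C)(C)C)/C(C)=C\[C@@H](O[Si](C)(C)C(C)(C)C)/C=C(\COCc2ccc(OC)cc2)/C1
A3 | alternative 3 | iodo ketone (ring-B C1 enone, C6 quaternary with OTMS and the Z side chain C5=C4–C3(OAc)–C2H2I) | CC1=C[C@@H](OC(=O)/C(C)=C/C)[C@@H](CC2OCCO2)[C@](O[Si](C)(C)C)(/C=C(/CO[Si](C)(C)C(C)(C)C)[C@@H](OC(C)=O)CI)C1=O
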